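The cyclohexene ring is cut at C6–C1. C6 bears an oxygen, the carboxyl-level carbon C7 and the allylic carbon C1 next to C2=C3, the substitution that an ester-enolate Claisen rearrangement leaves behind, and the trans oxygens on C4 and C5 map onto C4 and C3 of D-glucose. A D-gluco-heptenono-1,5-lactone with an E enol ether side chain is therefore rearranged through its silyl ketene acetal. One boat [3,3] shift forms C6–C1 and C2=C3, closes the carbocycle, passes the chirality of sugar C5 to C6 and fixes C1 from the alkene geometry. The precursor is a 2,3-di-O-silyl, 4-O-PMB lactone with a PMB enol ether, made from D-glucose; five steps finish the target.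

Key step: step 10

Remarks: C1–C7 are target locants (C1, C4 benzoates; C6 carries C7H2OH). "Sugar C" locants refer to the heptose chain (sugar C1 = C7, sugar C2 = C6, sugar C3 = C5, sugar C4 = C4, sugar C7 = C1). TBS = tert-butyldimethylsilyl, PMB = 4-methoxybenzyl.
Assumption: silyl glycosides 5–13 are drawn as β-anomers; the anomeric centre is cleared at lactol 14, so any α-anomer from step 2 would follow the same course.

Step 1
Reactants: 1 D-glucose; 2 4-methoxybenzaldehyde dimethyl acetal
Product: 3 4,6-O-[(R)-4-methoxybenzylidene]-D-glucopyranose (α/β)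
Conditions: TsOH·H2O (cat.), DMF, 50 °C, 200 mbar
Reagents that add atoms: 4-methoxybenzaldehyde dimethyl acetal, COc1ccc(C(OC)OC)cc1
Why: Acid-catalysed transacetalisation under thermodynamic control should give the trans-fused 4,6-O-arylidene acetal, the new acetal carbon taking the R configuration that puts the aryl group equatorial on the 1,3-dioxane chair.

Step 2
Reactants: 3 4,6-O-[(R)-4-methoxybenzylidene]-D-glucopyranose; 4 tert-butyldimethylsilyl triflate
Product: 5 tert-butyldimethylsilyl 2,3-di-O-TBS-4,6-O-[(R)-4-methoxybenzylidene]-β-D-glucopyranoside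
Conditions: 2,6-lutidine, CH2Cl2, −20 °C → rt
Reagents that add atoms: tert-butyldimethylsilyl triflate, CC(C)(C)[Si](C)(C)OS(=O)(=O)C(F)(F)F
Why: Silyl triflate O-silylation with a hindered pyridine base should cap the anomeric, C2 and C3 hydroxyls in one operation without opening the acetal, the anomeric group becoming a fluoride-labile silyl acetal (β shown) whose configuration is of no consequence.

Step 3
Reactants: 5 tert-butyldimethylsilyl 2,3-di-O-TBS-4,6-O-[(R)-4-methoxybenzylidene]-β-D-glucopyranoside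
Product: 6 tert-butyldimethylsilyl 2,3-di-O-TBS-4-O-PMB-β-D-glucopyranoside (free 6-OH)
Conditions: i-Bu2AlH, CH2Cl2/toluene, −78 → 0 °C; Rochelle salt work-up
Reagents that add atoms: none
Why: Reductive opening of an arylidene acetal by a Lewis-acidic aluminium hydride: aluminium binds the less hindered O6, so hydride delivery to the benzylic carbon should leave the PMB ether on O4 and free the primary alcohol.

Step 4
Reactants: 6 tert-butyldimethylsilyl 2,3-di-O-TBS-4-O-PMB-β-D-glucopyranoside
Product: 7 tert-butyldimethylsilyl 2,3-di-O-TBS-4-O-PMB-β-D-gluco-hexodialdo-1,5-pyranoside (C6 aldehyde)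
Conditions: Dess–Martin periodinane, pyridine, CH2Cl2, 0 °C → rt; used crude
Reagents that add atoms: none
Why: Dess–Martin oxidation of the primary alcohol under buffered, non-basic conditions should give the α-alkoxy aldehyde without epimerisation at sugar C5 or β-elimination of the O4 ether.

Step 5
Reactants: 7 C6 aldehyde; 8 dimethyl (1-diazo-2-oxopropyl)phosphonate
Product: 9 tert-butyldimethylsilyl 6,7-dideoxy-2,3-di-O-TBS-4-O-PMB-β-D-gluco-hept-6-ynopyranoside
Conditions: K2CO3, MeOH, 0 °C → rt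
Reagents that add atoms: dimethyl (1-diazo-2-oxopropyl)phosphonate, COP(=O)(OC)C(=[N+]=[N-])C(C)=O
Why: Ohira–Bestmann (Seyferth–Gilbert) homologation, established for pyranose 6-aldehydes: the diazomethylphosphonate anion made in situ adds to the aldehyde and the derived alkylidene carbene rearranges to the terminal alkyne, the equatorial C5 substituent being also the thermodynamically preferred one.

Step 6
Reactants: 9 hept-6-ynopyranoside; 10 pinacolborane
Product: 11 tert-butyldimethylsilyl 6,7-dideoxy-7-(pinacolboryl)-2,3-di-O-TBS-4-O-PMB-β-D-gluco-hept-6(E)-enopyranoside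
Conditions: Cp2Zr(H)Cl (10 mol %), Et3N (10 mol %), CH2Cl2, 40 °C
Reagents that add atoms: pinacolborane, CC1(C)OBOC1(C)C
Why: Zirconocene-hydride-catalysed hydroboration adds H–B syn across the terminal alkyne with boron on the terminal carbon, which fixes the E geometry of the alkenylboronate.

Step 7
Reactants: 11 E alkenyl pinacol boronate; 12 4-methoxybenzyl alcohol
Product: 13 tert-butyldimethylsilyl 6-deoxy-4,7-di-O-PMB-2,3-di-O-TBS-β-D-gluco-hept-6(E)-enopyranoside (E PMB enol ether)
Conditions: Cu(OAc)2 (2 equiv), Et3N (4 equiv), excess 12, 4 Å MS, air, rt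
Reagents that add atoms: 4-methoxybenzyl alcohol, COc1ccc(CO)cc1
Why: Chan–Lam–Evans-type oxidative C–O coupling of an alkenyl pinacol boronate with an aliphatic alcohol: transmetalation to copper and C–O reductive elimination keep the alkene geometry, so the E enol ether should form under basic conditions that the silyl acetal tolerates.

Step 8
Reactants: 13 E PMB enol ether silyl glycoside
Product: 14 6-deoxy-4,7-di-O-PMB-2,3-di-O-TBS-D-gluco-hept-6(E)-enopyranose (lactol; α/β)
Conditions: Bu4NF/AcOH (1:1), THF, 0 °C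
Reagents that add atoms: none
Why: Buffered fluoride desilylation: the anomeric O–Si bond is a silyl acetal with a far better leaving oxygen than the hindered secondary silyl ethers and should be cleaved selectively, at a pH that spares the acid-labile enol ether.

Step 9
Reactants: 14 lactol
Product: 15 6-deoxy-4,7-di-O-PMB-2,3-di-O-TBS-D-gluco-hept-6(E)-enono-1,5-lactone
Conditions: (n-Pr4N)RuO4 (5 mol %), NMO, 4 Å MS, CH2Cl2, 0 °C → rt; Et3N-deactivated silica; used at once
Reagents that add atoms: none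
Why: Ley–Griffith oxidation converts the lactol into the δ-lactone under neutral conditions, which matter because the product is a vinylogous acylal and is taken on without delay.

Step 10
Reactants: 15 heptenono-1,5-lactone
Product: 19 1,4-di-O-PMB-5,6-di-O-TBS-cyclohex-2-ene-6-carboxylic acid (C7 = CO2H; configuration as in the target), via potassium enolate 16 (not isolated), via silyl ketene acetal 17 (not isolated), via trimethylsilyl ester 18 (not isolated)
Conditions: Me3SiCl, Et3N, THF, −78 °C, then KN(SiMe3)2 (toluene); −78 °C → rt, then 50 °C; aq. citric acid work-up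
Reagents that add atoms: none
Why: KN(SiMe3)2 removes H2 of 15 with Me3SiCl already present, so enolate 16 is O-silylated to cyclic ketene acetal 17, whose 1,5-diene (sugar C2=C1–O5–C5–C6=C7) undergoes a concerted suprafacial [3,3]-sigmatropic shift on warming that forms sugar C2–C7 (C6–C1), breaks C5–O5 and gives silyl ester 18, hydrolysed to 19 on work-up. The closest known reaction type is the Ireland–Claisen ring contraction of 6-alkenyl δ-lactones and of 6-alkenyl 1,4-dioxan-2-ones to cyclohexene- and dihydropyran-carboxylic acids. The six-membered carbocycle closes by the sigmatropic shift itself through a boat transition state of bicyclo[2.2.2]octane shape, the only one open because the lactone ties sugar C5 to C2. C6 is set by this tether: the enol ether arm hangs from the β face of sugar C5 and can reach C2 only on that face, so the carboxyl ends up cis to the C4 oxygen and trans to the C5 oxygen. C1 is set by the E alkene, which in the boat turns the OPMB group outward, away from the C3–C4 bridge and cis to the carboxyl. The step needs O-silylation to outrun E1cB loss of the sugar C3 silyloxy group, which the in-situ trap at −78 °C should secure, and the donor oxygen on the allyl terminus should let the shift run near room temperature.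

Step 11
Reactants: 19 cyclohexenecarboxylic acid
Product: 20 1,4-di-O-PMB-5,6-di-O-TBS-6-(hydroxymethyl)cyclohex-2-ene (C7 alcohol)
Conditions: LiAlH4, THF, 0 → 45 °C; Fieser work-up
Reagents that add atoms: none
Why: Hydride reduction of a carboxylic acid to the primary alcohol with LiAlH4, to which the isolated alkene, the benzylic ethers and the hindered silyl ethers are inert.

Step 12
Reactants: 20 C7 alcohol; 4 tert-butyldimethylsilyl triflate
Product: 21 1,4-di-O-PMB-5,6,7-tri-O-TBS tetrol
Conditions: 2,6-lutidine, CH2Cl2, 0 °C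
Reagents that add atoms: tert-butyldimethylsilyl triflate, CC(C)(C)[Si](C)(C)OS(=O)(=O)C(F)(F)F
Why: Silyl triflate O-silylation of the neopentyl-type primary alcohol; should base-induced silyl migration have occurred in step 11, the hydroxyl it frees is silylated as well, so that one tris-silyl ether results.

Step 13
Reactants: 21 bis-PMB tris-TBS ether
Product: 22 5,6,7-tri-O-TBS cyclohex-2-ene-1,4-diol
Conditions: DDQ, CH2Cl2/pH 7 buffer, 0 °C → rt
Reagents that add atoms: none
Why: Oxidative removal of both PMB ethers by DDQ (benzylic hydride abstraction, then hydrolysis of the oxocarbenium ion by the buffer) should leave the silyl ethers and the ring alkene untouched.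

Step 14
Reactants: 22 1,4-diol; 23 benzoyl chloride
Product: 24 1,4-di-O-benzoyl-5,6,7-tri-O-TBS derivative
Conditions: pyridine, DMAP (cat.), CH2Cl2, 0 → 40 °C
Reagents that add atoms: benzoyl chloride, O=C(Cl)c1ccccc1
Why: DMAP-catalysed acylation of the two secondary allylic alcohols, the only free hydroxyl groups in 22, should give the dibenzoate.

Step 15
Reactants: 24 dibenzoate tris-TBS ether
Product: 25 (1S,4R,5S,6S)-5,6-dihydroxy-6-(hydroxymethyl)cyclohex-2-ene-1,4-diyl dibenzoate (target)
Conditions: HF·pyridine, THF/pyridine, 0 °C → rt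
Reagents that add atoms: none
Why: Fluoride-induced Si–O cleavage with HF·pyridine removes the primary, secondary and tertiary silyl ethers under non-basic conditions, which should prevent benzoyl migration to the three hydroxyl groups set free.

Compound list
1 | D-glucose | O=C[C@H](O)[C@@H](O)[C@H](O)[C@H](O)CO | starting material
2 | 4-methoxybenzaldehyde dimethyl acetal | COc1ccc(C(OC)OC)cc1 | starting material
3 | 4,6-O-[(R)-4-methoxybenzylidene]-D-glucopyranose (α/β) | OC1[C@H](O)[C@@H](O)[C@@H]2O[C@H](c3ccc(OC)cc3)OC[C@H]2O1 | intermediate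
4 | tert-butyldimethylsilyl triflate | CC(C)(C)[Si](C)(C)OS(=O)(=O)C(F)(F)F | starting material
5 | tert-butyldimethylsilyl 2,3-di-O-TBS-4,6-O-[(R)-4-methoxybenzylidene]-β-D-glucopyranoside | CC(C)(C)[Si](C)(C)O[C@H]1[C@H](O[Si](C)(C)C(C)(C)C)[C@@H](O[Si](C)(C)C(C)(C)C)[C@@H]2O[C@H](c3ccc(OC)cc3)OC[C@H]2O1 | intermediate
6 | tert-butyldimethylsilyl 2,3-di-O-TBS-4-O-PMB-β-D-glucopyranoside | CC(C)(C)[Si](C)(C)O[C@H]1[C@H](O[Si](C)(C)C(C)(C)C)[C@@H](O[Si](C)(C)C(C)(C)C)[C@H](OCc2ccc(OC)cc2)[C@@H](CO)O1 | intermediate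
7 | C6 aldehyde of 6 | CC(C)(C)[Si](C)(C)O[C@H]1[C@H](O[Si](C)(C)C(C)(C)C)[C@@H](O[Si](C)(C)C(C)(C)C)[C@H](OCc2ccc(OC)cc2)[C@@H](C=O)O1 | intermediate
8 | dimethyl (1-diazo-2-oxopropyl)phosphonate | COP(=O)(OC)C(=[N+]=[N-])C(C)=O | starting material
9 | tert-butyldimethylsilyl 6,7-dideoxy-2,3-di-O-TBS-4-O-PMB-β-D-gluco-hept-6-ynopyranoside | CC(C)(C)[Si](C)(C)O[C@H]1[C@H](O[Si](C)(C)C(C)(C)C)[C@@H](O[Si](C)(C)C(C)(C)C)[C@H](OCc2ccc(OC)cc2)[C@@H](C#C)O1 | intermediate
10 | pinacolborane | CC1(C)OBOC1(C)C | starting material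
11 | E alkenyl pinacol boronate | CC(C)(C)[Si](C)(C)O[C@H]1[C@H](O[Si](C)(C)C(C)(C)C)[C@@H](O[Si](C)(C)C(C)(C)C)[C@H](OCc2ccc(OC)cc2)[C@@H](/C=C/B2OC(C)(C)C(C)(C)O2)O1 | intermediate
12 | 4-methoxybenzyl alcohol | COc1ccc(CO)cc1 | starting material
13 | E PMB enol ether silyl glycoside | CC(C)(C)[Si](C)(C)O[C@H]1[C@H](O[Si](C)(C)C(C)(C)C)[C@@H](O[Si](C)(C)C(C)(C)C)[C@H](OCc2ccc(OC)cc2)[C@@H](/C=C/OCc2ccc(OC)cc2)O1 | intermediate
14 | lactol, 6-deoxy-4,7-di-O-PMB-2,3-di-O-TBS-D-gluco-hept-6(E)-enopyranose (α/β) | OC1[C@H](O[Si](C)(C)C(C)(C)C)[C@@H](O[Si](C)(C)C(C)(C)C)[C@H](OCc2ccc(OC)cc2)[C@@H](/C=C/OCc2ccc(OC)cc2)O1 | intermediate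
15 | 6-deoxy-4,7-di-O-PMB-2,3-di-O-TBS-D-gluco-hept-6(E)-enono-1,5-lactone | O=C1[C@H](O[Si](C)(C)C(C)(C)C)[C@@H](O[Si](C)(C)C(C)(C)C)[C@H](OCc2ccc(OC)cc2)[C@@H](/C=C/OCc2ccc(OC)cc2)O1 | intermediate
16 | potassium enolate of 15 | [K+].[O-]C1=C(O[Si](C)(C)C(C)(C)C)[C@@H](O[Si](C)(C)C(C)(C)C)[C@H](OCc2ccc(OC)cc2)[C@@H](/C=C/OCc2ccc(OC)cc2)O1 | intermediate
17 | trimethylsilyl ketene acetal of 15 | C[Si](C)(C)OC1=C(O[Si](C)(C)C(C)(C)C)[C@@H](O[Si](C)(C)C(C)(C)C)[C@H](OCc2ccc(OC)cc2)[C@@H](/C=C/OCc2ccc(OC)cc2)O1 | intermediate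
18 | trimethylsilyl ester of 19 | COc1ccc(CO[C@H]2C=C[C@@H](OCc3ccc(OC)cc3)[C@H](O[Si](C)(C)C(C)(C)C)[C@@]2(O[Si](C)(C)C(C)(C)C)C(=O)O[Si](C)(C)C)cc1 | intermediate
19 | 1,4-di-O-PMB-5,6-di-O-TBS-cyclohex-2-ene-6-carboxylic acid | COc1ccc(CO[C@H]2C=C[C@@H](OCc3ccc(OC)cc3)[C@H](O[Si](C)(C)C(C)(C)C)[C@@]2(O[Si](C)(C)C(C)(C)C)C(=O)O)cc1 | intermediate
20 | C7 alcohol | COc1ccc(CO[C@H]2C=C[C@@H](OCc3ccc(OC)cc3)[C@H](O[Si](C)(C)C(C)(C)C)[C@@]2(O[Si](C)(C)C(C)(C)C)CO)cc1 | intermediate
21 | 1,4-di-O-PMB-5,6,7-tri-O-TBS tetrol | COc1ccc(CO[C@H]2C=C[C@@H](OCc3ccc(OC)cc3)[C@H](O[Si](C)(C)C(C)(C)C)[C@@]2(O[Si](C)(C)C(C)(C)C)CO[Si](C)(C)C(C)(C)C)cc1 | intermediate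
22 | 5,6,7-tri-O-TBS 1,4-diol | O[C@H]1C=C[C@@H](O)[C@H](O[Si](C)(C)C(C)(C)C)[C@@]1(O[Si](C)(C)C(C)(C)C)CO[Si](C)(C)C(C)(C)C | intermediate
23 | benzoyl chloride | O=C(Cl)c1ccccc1 | starting material
24 | 1,4-di-O-benzoyl-5,6,7-tri-O-TBS derivative | O=C(O[C@H]1C=C[C@@H](OC(=O)c2ccccc2)[C@H](O[Si](C)(C)C(C)(C)C)[C@@]1(O[Si](C)(C)C(C)(C)C)CO[Si](C)(C)C(C)(C)C)c1ccccc1 | intermediate
25 | (1S,4R,5S,6S)-5,6-dihydroxy-6-(hydroxymethyl)cyclohex-2-ene-1,4-diyl dibenzoate | O=C(O[C@H]1C=C[C@@H](OC(=O)c2ccccc2)[C@H](O)[C@@]1(O)CO)c1ccccc1 | target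

Total step count: 15. Longest linear sequence: 15 steps from D-glucose (1).

Steps most likely to fail

Step 10. The enolate may expel the sugar C3 silyloxy group (E1cB) before it is silylated, or the allylic lactone C–O bond may ionise before the shift. The fallback gives up the enolate and makes the same bond at the aldehyde level. It sets out from lactol 14: MsCl/Et3N should give the α-glycosyl chloride F1, and DBU-induced anti elimination of HCl the 2-silyloxy glycal F2. This allyl vinyl ether, heated in toluene (sealed tube, trace Et3N), should undergo the Claisen rearrangement known for 5-vinyl glycals, through the same boat, to cyclohexene carbaldehyde F3. NaBH4 reduction returns to alcohol 20.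

Step 7. Protodeboronation or oxidative homocoupling of the hindered alkenylboronate may outrun alkoxide transfer from copper with a bulky, non-volatile alcohol. The fallback reverses the polarity of the alkene partner. It sets out from aldehyde 7: Takai olefination (CrCl2, CHI3, THF) should give E vinyl iodide F4, and copper-catalysed C–O coupling with alcohol 12 (CuI, 3,4,7,8-tetramethyl-1,10-phenanthroline, Cs2CO3, toluene, 80 °C) keeps the geometry and returns to enol ether 13.

Step 8. Fluoride may also remove or shift the C2/C3 silyl ethers, or the buffer may hydrolyse the vinylogous acetal. The fallback drops the need for selective cleavage. It sets out from 13: excess Bu4NF/AcOH at rt removes all three silyl groups to give triol lactol F5. Ag2CO3 on Celite (toluene, 80 °C) oxidises only the lactol, giving 2,3-dihydroxy lactone F6. Silylation with 4 and 2,6-lutidine at −78 °C returns to lactone 15.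

Further compounds
F1 | step 10 | α-glycosyl chloride of 14 | Cl[C@@H]1[C@H](O[Si](C)(C)C(C)(C)C)[C@@H](O[Si](C)(C)C(C)(C)C)[C@H](OCc2ccc(OC)cc2)[C@@H](/C=C/OCc2ccc(OC)cc2)O1
F2 | step 10 | 2-silyloxy glycal (1,5-anhydro-hepta-1,6(E)-dienitol) | C1=C(O[Si](C)(C)C(C)(C)C)[C@@H](O[Si](C)(C)C(C)(C)C)[C@H](OCc2ccc(OC)cc2)[C@@H](/C=C/OCc2ccc(OC)cc2)O1
F3 | step 10 | 1,4-di-O-PMB-5,6-di-O-TBS-cyclohex-2-ene-6-carbaldehyde | COc1ccc(CO[C@H]2C=C[C@@H](OCc3ccc(OC)cc3)[C@H](O[Si](C)(C)C(C)(C)C)[C@@]2(O[Si](C)(C)C(C)(C)C)C=O)cc1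
F4 | step 7 | E vinyl iodide silyl glycoside | CC(C)(C)[Si](C)(C)O[C@H]1[C@H](O[Si](C)(C)C(C)(C)C)[C@@H](O[Si](C)(C)C(C)(C)C)[C@H](OCc2ccc(OC)cc2)[C@@H](/C=C/I)O1
F5 | step 8 | 6-deoxy-4,7-di-O-PMB-D-gluco-hept-6(E)-enopyranose (triol lactol) | OC1[C@H](O)[C@@H](O)[C@H](OCc2ccc(OC)cc2)[C@@H](/C=C/OCc2ccc(OC)cc2)O1
F6 | step 8 | 6-deoxy-4,7-di-O-PMB-D-gluco-hept-6(E)-enono-1,5-lactone (2,3-diol) | O=C1[C@H](O)[C@@H](O)[C@H](OCc2ccc(OC)cc2)[C@@H](/C=C/OCc2ccc(OC)cc2)O1
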